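**Retrosynthetic overview**
1. Target 15 ⇒ vinylcyclopentane acid 13 + oct-1-en-3-one 14 by a late E-selective cross-metathesis at C13=C14, so the enone arrives at the ketone oxidation level with no protecting group at C15.
2. 13 ⇒ vinyl lactol 10 + ylide 12 by a Z-selective Wittig reaction (C5=C6).
3. 10 ⇒ enal acetal 5 by copper-catalysed conjugate vinylation with silyl trapping (sets C12), then excision of the formyl carbon by ozonolysis and reduction (sets C11).
4. 5 ⇒ bicyclic enal lactol 4 ⇒ two molecules of succinaldehyde 2 by an L-proline aldol / aldol-condensation cascade (sets C8 and C9; this is the bold key step).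
5. Ring order: the cyclopentene closes first (intramolecular aldol condensation), the lactol (tetrahydrofuranol) ring closes onto it in the same pot, and the lactol ring is opened again in the Wittig step.

Assumption: 1 is the commercial cis/trans mixture, the lactol and acetal carbon is carried as an anomeric mixture, and the geometry of silyl enol ether 7 is inconsequential.

**Step 1**
Reactants: 1 2,5-dimethoxytetrahydrofuran
Product: 2 succinaldehyde (butanedial)
Conditions: H2O, 90 °C, 2 h; distil off MeOH/H2O; extract (CH2Cl2); vacuum distil; use at once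
Reagents that add atoms: water, O
Why: Hydrolysis of the cyclic bis-acetal is driven to the dialdehyde by distilling out methanol (acetal hydrolysis).

**Step 2**
Reactants: 2 succinaldehyde (two molecules)
Product: 4 (3aR,6aS)-2-hydroxy-3,3a,6,6a-tetrahydro-2H-cyclopenta[b]furan-5-carbaldehyde (bicyclic enal lactol; anomeric mixture), via aldol trialdehyde 3 (not isolated)
Conditions: L-proline (2 mol %), EtOAc, rt, 20 h; then [Bn2NH2][OCOCF3] (2 mol %), rt → 65 °C
Reagents that add atoms: none
Why: L-proline enamine catalysis gives the anti-selective intermolecular aldol reaction through the hydrogen-bonded chair transition state (sets the future C8 and C9 as 2S,3S in 3 with high er), and the ammonium trifluoroacetate then promotes the intramolecular aldol condensation to the cyclopentenecarbaldehyde, whose secondary hydroxyl closes onto the pendant aldehyde as the cis-fused lactol.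

**Step 3**
Reactants: 4 bicyclic enal lactol
Product: 5 (3aR,6aS)-2-methoxy-3,3a,6,6a-tetrahydro-2H-cyclopenta[b]furan-5-carbaldehyde (anomeric mixture)
Conditions: MeOH, Amberlyst 15, MgSO4, CH2Cl2, rt
Reagents that add atoms: methanol, CO
Why: In this Fischer-type acetalisation the lactol ionises to its oxocarbenium ion far faster than the conjugated aldehyde is acetalised, so only the anomeric OH is exchanged while MgSO4 removes water.

**Step 4**
Reactants: 5 enal methyl acetal; 6 vinylmagnesium bromide
Product: 7 (3aR,4R,6aS)-4-ethenyl-2-methoxy-5-[(trimethylsilyloxy)methylidene]hexahydro-2H-cyclopenta[b]furan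
Conditions: CH2=CHMgBr (1.5 equiv), CuBr·SMe2 (10 mol %), TMSCl (2 equiv), HMPA (2 equiv), THF, −78 °C; then Et3N, cold aq. NaHCO3/hexane work-up; used crude
Reagents that add atoms: chlorotrimethylsilane, C[Si](C)(C)Cl
Why: In this copper-catalysed, TMSCl/HMPA-accelerated conjugate addition of a Grignard reagent to an enal, the vinyl group is delivered to C12 on the convex face, anti to the cis-fused tetrahydrofuran ring on the neighbouring C8, and silyl trapping of the enolate suppresses 1,2-addition.

**Step 5**
Reactants: 7 silyl enol ether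
Product: 9 (3aR,4R,5R,6aS)-4-ethenyl-2-methoxyhexahydro-2H-cyclopenta[b]furan-5-ol, via ketone 8 (not isolated)
Conditions: O3 (about 1 equiv, stopped at consumption of 7), CH2Cl2/MeOH 3:1, −78 °C; then NaBH4, −78 °C → rt
Reagents that add atoms: ozone, [O-][O+]=O
Why: Ozonolysis with reductive work-up excises the formyl carbon, because the electron-rich silyl enol ether reacts far faster than the monosubstituted vinyl group, and NaBH4 then reduces the C11 ketone in situ from the convex face (before the β,γ-unsaturated ketone can epimerise or conjugate) to give the 11α-alcohol trans to the vinyl group.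

**Step 6**
Reactants: 9 acetal alcohol
Product: 10 (3aR,4R,5R,6aS)-4-ethenylhexahydro-2H-cyclopenta[b]furan-2,5-diol (anomeric mixture)
Conditions: 1.5% aq. HCl/THF 3:2, rt
Reagents that add atoms: water, O
Why: Mild aqueous acid hydrolysis of the mixed methyl acetal gives the lactol without touching the vinyl group or any stereocentre.

**Step 7**
Reactants: 10 vinyl lactol; 11 (4-carboxybutyl)triphenylphosphonium bromide
Product: 13 (5Z)-7-[(1R,2R,3R,5S)-2-ethenyl-3,5-dihydroxycyclopentyl]hept-5-enoic acid, via phosphonium ylide 12 (not isolated)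
Conditions: 11 (6 equiv), KOtBu (12 equiv), THF, 0 °C; add 10, 0 °C → rt; aq. HCl to pH 4
Reagents that add atoms: none
Why: Wittig olefination of the open hydroxy-aldehyde tautomer of the lactol with a non-stabilised ylide gives the 5Z alkene under kinetic control, with excess ylide covering the free OH groups.

**Step 8**
Reactants: 13 vinyl diol acid; 14 oct-1-en-3-one
Product: 15 15-keto-PGF2α, (5Z)-7-[(1R,2R,3R,5S)-3,5-dihydroxy-2-[(1E)-3-oxooct-1-en-1-yl]cyclopentyl]hept-5-enoic acid
Conditions: 14 (5 equiv), second-generation Hoveyda–Grubbs catalyst [RuCl2(H2IMes)(=CH-C6H4-2-OiPr)] (5 mol %), CH2Cl2, 40 °C, Ar sparge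
Reagents that add atoms: none
Why: In this olefin cross-metathesis the ruthenium alkylidene loads on the terminal vinyl group and is captured by the excess electron-poor enone to give the E enone with loss of ethylene, while the internal Z alkene is less reactive, ring closure onto it would need a strained trans-fused bicyclo[3.3.0]octene, and the catalyst tolerates free OH and CO2H.

**Compound list**
1 | 2,5-dimethoxytetrahydrofuran (cis/trans mixture) | COC1CCC(OC)O1 | starting material
2 | succinaldehyde | O=CCCC=O | intermediate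
3 | (2S,3S)-3-hydroxy-2-(2-oxoethyl)hexanedial (aldol trialdehyde, not isolated) | O=CC[C@H](C=O)[C@@H](O)CCC=O | intermediate
4 | (3aR,6aS)-2-hydroxy-3,3a,6,6a-tetrahydro-2H-cyclopenta[b]furan-5-carbaldehyde | O=CC1=C[C@H]2CC(O)O[C@H]2C1 | intermediate
5 | (3aR,6aS)-2-methoxy-3,3a,6,6a-tetrahydro-2H-cyclopenta[b]furan-5-carbaldehyde | O=CC1=C[C@H]2CC(OC)O[C@H]2C1 | intermediate
6 | vinylmagnesium bromide | C=C[Mg]Br | starting material
7 | (3aR,4R,6aS)-4-ethenyl-2-methoxy-5-[(trimethylsilyloxy)methylidene]hexahydro-2H-cyclopenta[b]furan | C=C[C@@H]1[C@H]2CC(OC)O[C@H]2CC1=CO[Si](C)(C)C | intermediate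
8 | (3aR,4R,6aS)-4-ethenyl-2-methoxyhexahydro-2H-cyclopenta[b]furan-5-one (not isolated) | C=C[C@@H]1[C@H]2CC(OC)O[C@H]2CC1=O | intermediate
9 | (3aR,4R,5R,6aS)-4-ethenyl-2-methoxyhexahydro-2H-cyclopenta[b]furan-5-ol | C=C[C@@H]1[C@H]2CC(OC)O[C@H]2C[C@H]1O | intermediate
10 | (3aR,4R,5R,6aS)-4-ethenylhexahydro-2H-cyclopenta[b]furan-2,5-diol | C=C[C@@H]1[C@H]2CC(O)O[C@H]2C[C@H]1O | intermediate
11 | (4-carboxybutyl)triphenylphosphonium bromide | OC(=O)CCCC[P+](c1ccccc1)(c1ccccc1)c1ccccc1.[Br-] | starting material
12 | potassium 5-(triphenylphosphoranylidene)pentanoate (ylide, not isolated) | [K+].[O-]C(=O)CCCC=P(c1ccccc1)(c1ccccc1)c1ccccc1 | intermediate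
13 | (5Z)-7-[(1R,2R,3R,5S)-2-ethenyl-3,5-dihydroxycyclopentyl]hept-5-enoic acid | C=C[C@@H]1[C@@H](C/C=C\CCCC(=O)O)[C@@H](O)C[C@H]1O | intermediate
14 | oct-1-en-3-one | CCCCCC(=O)C=C | starting material
15 | 15-keto-PGF2α | CCCCCC(=O)/C=C/[C@@H]1[C@@H](C/C=C\CCCC(=O)O)[C@@H](O)C[C@H]1O | target

**Totals**
Total step count: 8. Longest linear sequence: 8 steps (1 → 15).

**Three steps most likely to fail**

Step 8 (highest risk). The 5Z alkene may be cleaved, scrambled or isomerised during the cross-metathesis. The fallback sets out from 10, before the Z alkene exists. Cross-metathesis of 10 with commercial (S)-oct-1-en-3-ol under the same ruthenium catalyst gives (3aR,4R,5R,6aS)-4-[(1E,3S)-3-hydroxyoct-1-en-1-yl]hexahydro-2H-cyclopenta[b]furan-2,5-diol F3. Wittig reaction of F3 with ylide 12 (from 11 and KOtBu, as in step 7) gives PGF2α F4. Chemoselective oxidation of the allylic C15 hydroxyl with 2,3-dichloro-5,6-dicyano-1,4-benzoquinone in dioxane at rt leaves the two ring carbinols alone and comes back to the route at 15.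

Step 5. Ozone may also attack the vinyl group. The fallback sets out from 7 and replaces ozonolysis by electrophilic epoxidation, which discriminates more strongly for the enol ether. Rubottom oxidation (mCPBA, NaHCO3, CH2Cl2, −20 °C; then K2CO3, MeOH) gives (3aR,4R,6aS)-4-ethenyl-5-hydroxy-2-methoxyhexahydro-2H-cyclopenta[b]furan-5-carbaldehyde F2 (C5 epimers, inconsequential). Cleavage of this α-hydroxy aldehyde with NaIO4 in THF/H2O comes back to the route at ketone 8, which is reduced at once with NaBH4 to 9.

Step 4. The Grignard reagent may add 1,2 to the aldehyde, or the labile enol ether may be lost. The fallback sets out from 5 and separates C–C bond formation from silylation. Rhodium-catalysed conjugate addition of potassium vinyltrifluoroborate, K[CH2=CHBF3], with [Rh(OH)(cod)]2 (2.5 mol %) in dioxane/H2O at 50 °C, again on the convex face, gives (3aR,4R,6aS)-4-ethenyl-2-methoxyhexahydro-2H-cyclopenta[b]furan-5-carbaldehyde F1 (C5 epimers, inconsequential). Soft enolisation and silylation (TMSCl, Et3N, NaI, MeCN) comes back to the route at 7.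

Step 2 is low-yielding by nature (oligomerisation of succinaldehyde), but it is the first bond-forming step, uses a very cheap feedstock and is accepted as the price of the short route.

**Further compounds**
F1 | step 4 | (3aR,4R,6aS)-4-ethenyl-2-methoxyhexahydro-2H-cyclopenta[b]furan-5-carbaldehyde | C=C[C@@H]1[C@H]2CC(OC)O[C@H]2CC1C=O
F2 | step 5 | (3aR,4R,6aS)-4-ethenyl-5-hydroxy-2-methoxyhexahydro-2H-cyclopenta[b]furan-5-carbaldehyde | C=C[C@@H]1[C@H]2CC(OC)O[C@H]2CC1(O)C=O
F3 | step 8 | (3aR,4R,5R,6aS)-4-[(1E,3S)-3-hydroxyoct-1-en-1-yl]hexahydro-2H-cyclopenta[b]furan-2,5-diol | CCCCC[C@H](O)/C=C/[C@@H]1[C@H]2CC(O)O[C@H]2C[C@H]1O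
F4 | step 8 | PGF2α, (5Z)-7-[(1R,2R,3R,5S)-3,5-dihydroxy-2-[(1E,3S)-3-hydroxyoct-1-en-1-yl]cyclopentyl]hept-5-enoic acid | CCCCC[C@H](O)/C=C/[C@@H]1[C@@H](C/C=C\CCCC(=O)O)[C@@H](O)C[C@H]1O
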